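## The problem

The target **10** is 8-(3,4-dimethoxyphenyl)-2,6-dimethoxynaphthalene-1,4-dione. It is numbered here with the quinone ring A as C1(=O)–C2(OMe)=C3H–C4(=O), the fusion carbons as C4a and C8a, the benzo ring B as C5–C8 (C6–OMe, C8–aryl) and the pendant dimethoxyphenyl ring as ring C. The molecule has no stereocentre, so the difficulty is regiochemical. The C2 methoxy must sit next to the carbonyl (C1) that is peri to the aryl-bearing C8, and in ring B the methoxy and the aryl must be meta to each other with C5 and C7 left as CH. The only stereochemical element that can control anything is one the route creates itself: the geometry of a trisubstituted alkene, which decides which of two aryl rings can reach a ring closure. The crowded C1/C8 peri relationship argues against a late biaryl coupling at C8 and for carrying the C8–aryl bond in from an open-chain stage. The methoxyquinone is a vinylogous ester that will not tolerate nucleophiles, strong base or reducing agents, so it should be unveiled last. On the way an acid-labile enol ether and several electron-rich, easily over-oxidised arenes have to be respected. The key step is possible because opening ring B between C4a and C5 makes C5 the terminal carbon of a 2-methoxydiene C5=C6(OMe)–C7=C8, and leaves C4a as an arene carbon para to the C2 oxygen and the only hydrogen-bearing ortho carbon of ring A. These are two electron-rich carbons that can be joined by removing two electrons and two protons.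

## Retrosynthesis

**10 ⇒ 9.** The C4 oxygen and the quinone oxidation level are removed, leaving 8-(3,4-dimethoxyphenyl)-2,6-dimethoxynaphthalen-1-ol **9**. Oxidative demethylation of a C1 methyl ether would have to choose among five methyl ethers on three electron-rich rings. A free hydroxyl instead singles out ring A. The C2 methoxy blocks the ortho position, so a Teuber oxidation can deliver oxygen only to C4. The precursor is fully aromatic and robust.

**9 ⇒ 8.** The O1–benzyl bond is cut, giving 1-(benzyloxy)-8-(3,4-dimethoxyphenyl)-2,6-dimethoxynaphthalene **8**. Benzyl distinguishes O1 from the four methyl ethers. It should survive an organolithium, a titanium methylidene and the anode, and it leaves by neutral hydrogenolysis that touches nothing else.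

**8 ⇒ 7.** The C4a–C5 bond of ring B is cut, which opens **8** to the (Z)-1,1-diaryl-3-methoxybuta-1,3-diene **7**.
- The neighbouring cut at the biaryl bond C8–C1' would require a regiodefined, peri-hindered 8-halonaphthalene first.
- A Friedel–Crafts closure at C8–C8a would have to attack the ring-A position flanked by two substituents.
- The C4a–C5 cut lets every substituent of ring B be placed on an open chain, with C6–OMe and C8–aryl already at their final oxidation level.
- The forward reaction must join two nucleophilic carbons oxidatively. It must use ring A and not ring C, and it must stop at the naphthalene.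

**7 ⇒ 6.** The terminal methylene C5 is removed, so the enol ether becomes the ester carbonyl of methyl (Z)-3,3-diarylacrylate **6**. Making the enol ether from a methyl ketone by ketalisation and elimination would cost a step more and would expose the alkene geometry to acid. Carbonyl methylenation of the ester is non-acidic, and the ester methoxy becomes the C6 methoxy of the target.

**6 ⇒ 4 + 5.** The C8–C1' bond and the C7–H bond are cut, giving arylpropiolate **4** and 3,4-dimethoxyphenylboronic acid **5**. Olefination of an unsymmetrical diaryl ketone would give no geometric control. A syn-hydroarylation sets the geometry by mechanism: the incoming ring C ends up cis to the new hydrogen, so ring A is cis to the ester.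

**4 ⇒ 2 ⇒ 1.** The C6–C7 bond is cut (acylation of the lithium acetylide **3** derived from alkyne **2**), and then the alkyne carbon C7 is removed (one-carbon homologation of aldehyde **1**, whose formyl carbon becomes C8). Both are routine operations on a catalogue aldehyde that already carries the O1/O2 pattern of ring A.

## Roads not taken

**Alternative 1:** Ring B is cut at three bonds (C4a–C8a, C5–C6, C7–C8), which also opens the carbocycle that becomes ring A. The precursors are 1-(3,4-dimethoxyphenyl)octa-1,7-diyn-3-one A1 and methoxyacetylene A2. Forward, Cp*RuCl(cod) (divalent ruthenium) would join them in a [2+2+2] cycloaddition to 8-(3,4-dimethoxyphenyl)-6-methoxy-3,4-dihydronaphthalen-1(2H)-one A3.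
- Merits: three bonds and two rings form in one operation, the assembly is convergent, and the C1 carbonyl is already peri to the aryl. Base-mediated autoxidation of A3 to 8-(3,4-dimethoxyphenyl)-2-hydroxy-6-methoxynaphthalene-1,4-dione A4 and O-methylation could finish the synthesis, so the step count would be comparable to the chosen plan or slightly lower.
- Weak points: placing the methoxy at C6 and not C7 depends on a steric bias in the unsymmetrical ruthenacycle. A 1,7-diyne closing a six-membered carbocycle is a poorer substrate than the usual 1,6-diynes. A2 is volatile, labile, prone to self-trimerisation and not a shelf reagent. All oxygenation of ring A beyond C1 must be introduced late by autoxidation beside two electron-rich rings.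
- Comparison: in bonds formed per step this road is better. The chosen plan sets against it that every substituent position is fixed by constitution or by an alkene geometry that can be checked before ring closure, that all reagents are shelf-stable, and that the O1/O2 pattern of ring A is bought.

**Alternative 2:** Ring B is cut at C4a–C5 and C8–C8a into 2-methoxy-1,4-benzoquinone A5 and (E)-1-(3,4-dimethoxyphenyl)-3-(tert-butyldimethylsilyloxy)buta-1,3-diene A6. A thermal Diels–Alder reaction at the unsubstituted quinone double bond would give the endo, cis-fused adduct A7, 8-(3,4-dimethoxyphenyl)-6-(tert-butyldimethylsilyloxy)-2-methoxy-4a,5,8,8a-tetrahydronaphthalene-1,4-dione.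
- Merits: both components are one or two steps from catalogue compounds, two ring bonds form at once, and ring A arrives as the finished methoxyquinone. Both diene substituents direct the same terminus towards the quinone carbon β to the more electron-poor carbonyl C1, which matches the target.
- Weak points: the regiochemistry is a kinetic preference resting on the electronic difference between the two quinone carbonyls, not a structural necessity. After cycloaddition ring B is four hydrogens short of aromatic and its C6 oxygen is a silyl enol ether. Enolisation, two dehydrogenations, desilylation and a selective O-methylation must then be done on a base- and nucleophile-sensitive methoxyquinone.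
- Comparison: on step count and precedent this road is at least as good as the chosen one. It is probably one or two steps shorter and uses known reaction types throughout. The chosen plan sets against it regiochemistry that is enforced and not merely preferred, a ring B that is formed aromatic with its methyl ether in place, and a quinone that appears only in the last step.

**Alternative 3:** Ring C is cut at C1'–C2' and C5'–C6' into 8-ethynyl-1,2,4,6-tetramethoxynaphthalene A8 and 2,3-dimethoxybuta-1,3-diene A9. CoBr2(dppe) with zinc and ZnI2 (monovalent cobalt formed in situ) would join them in a neutral [4+2] cycloaddition to 8-(4,5-dimethoxycyclohexa-1,4-dien-1-yl)-1,2,4,6-tetramethoxynaphthalene A10. Dehydrogenation of ring C and oxidative demethylation of ring A would follow.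
- Merits: the diene is symmetrical, so the cycloaddition has no regiochemical question. The conditions are mild, and ring C could be varied late.
- Weak points: the step builds the one ring that can be bought as a boronic acid. A8 is a regiodefined pentasubstituted naphthalene with a peri alkyne and is harder to make than the target skeleton itself. The bis-enol ether A10 is acid-sensitive. The final oxidative demethylation must distinguish the trimethoxy ring A from the newly formed dimethoxyphenyl ring.
- Comparison: this road is clearly longer and moves the real problem, the substituted naphthalene, into the starting material. Its one advantage is a cycloaddition of established type as key step, whereas the chosen plan relies on an untested oxidative closure.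

Key step: step 5

Remark: aldehyde **1** and boronic acid **5** are taken as catalogue compounds. The target has no stereocentre; the only stereochemical element of the route is the Z alkene of **6** and **7**.

## Route

Step 1
Reactants: 1 2-(benzyloxy)-3-methoxybenzaldehyde
Product: 2 2-(benzyloxy)-1-ethynyl-3-methoxybenzene
Conditions: dimethyl (1-diazo-2-oxopropyl)phosphonate, K2CO3, MeOH, 0 °C to rt
Reagents that add atoms: dimethyl (1-diazo-2-oxopropyl)phosphonate, CC(=O)C(=[N+]=[N-])P(=O)(OC)OC
Why: Ohira–Bestmann (Seyferth–Gilbert) homologation: methanolysis of the reagent gives the diazomethylphosphonate anion, which adds to the aldehyde, and loss of phosphate and dinitrogen gives the terminal alkyne; the base is mild enough for the benzyl and methyl ethers.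

Step 2
Reactants: 2 2-(benzyloxy)-1-ethynyl-3-methoxybenzene
Product: 4 methyl 3-[2-(benzyloxy)-3-methoxyphenyl]prop-2-ynoate, via lithium acetylide 3 (not isolated)
Conditions: n-BuLi, THF, −78 °C; then ClCO2Me, −78 °C to 0 °C
Reagents that add atoms: methyl chloroformate, COC(Cl)=O
Why: Deprotonation of the terminal alkyne and C-acylation of the acetylide with a chloroformate is a standard route to arylpropiolates; at −78 °C the alkyne C–H is far more acidic than any benzylic or aryl position.

Step 3
Reactants: 4 methyl 3-[2-(benzyloxy)-3-methoxyphenyl]prop-2-ynoate; 5 3,4-dimethoxyphenylboronic acid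
Product: 6 methyl (Z)-3-[2-(benzyloxy)-3-methoxyphenyl]-3-(3,4-dimethoxyphenyl)prop-2-enoate
Conditions: CuOAc (5 mol%), MeOH, rt
Reagents that add atoms: none
Why: Copper-catalysed syn-hydroarylation of an arylpropiolate: the arylcopper (monovalent copper) formed by transmetalation adds across the alkyne with the aryl at the β-carbon, and the alkenylcopper is protonated by methanol with retention. Ring C and the new hydrogen are therefore cis, and ring A is cis to the ester (Z); ortho-alkoxyaryl propiolates are established substrates for this reaction.

Step 4
Reactants: 6 methyl (Z)-3-[2-(benzyloxy)-3-methoxyphenyl]-3-(3,4-dimethoxyphenyl)prop-2-enoate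
Product: 7 2-(benzyloxy)-1-[(1Z)-1-(3,4-dimethoxyphenyl)-3-methoxybuta-1,3-dien-1-yl]-3-methoxybenzene
Conditions: Cp2TiMe2, PhMe/THF, 70 °C, dark; filtration through basic Al2O3 (Et3N)
Reagents that add atoms: dimethyltitanocene (Petasis reagent, Cp2TiMe2), [CH3-].[CH3-].c1cc[cH-]c1.c1cc[cH-]c1.[Ti+4]
Why: Petasis methylenation: the titanocene methylidene formed on heating adds to the ester carbonyl, and the oxatitanacyclobutane collapses to the methyl enol ether, a known way from enoates to 2-alkoxydienes. The medium is non-acidic, so neither the enol ether nor the alkene geometry should be disturbed.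

Step 5
Reactants: 7 2-(benzyloxy)-1-[(1Z)-1-(3,4-dimethoxyphenyl)-3-methoxybuta-1,3-dien-1-yl]-3-methoxybenzene
Product: 8 1-(benzyloxy)-8-(3,4-dimethoxyphenyl)-2,6-dimethoxynaphthalene
Conditions: RVC anode, Pt cathode, undivided cell, constant current, about 2.1 F/mol, LiClO4 (0.1 M), 2,6-lutidine, MeOH/CH2Cl2 (1:4), rt
Reagents that add atoms: none
Why: Proposed new method: anodic one-electron oxidation should take an electron from the methoxydiene/aryl π-system of 7, its most easily oxidised part, and the resulting radical cation should be attacked at its terminal carbon C5 by C4a of the twisted, still electron-rich ring A; this is the polarity seen when anodically generated enol ether radical cations are trapped at their β-carbon by tethered electron-rich arenes, which is the closest known reaction type (oxidative iodine-and-light cyclisation of 1-aryl-1,3-dienes to naphthalenes is the other). Ring B, the only ring formed, closes in a 6-endo-trig sense, equivalently a radical-cation 6π closure of the C5=C6–C7=C8–C8a=C4a triene. Loss of the C4a proton to 2,6-lutidine restores ring A and leaves an α-methoxy allyl radical over C6–C8, which is oxidised at once to the oxocarbenium ion; loss of a C5 proton then makes ring B aromatic with the methoxy on C6 and ring C on C8. No stereocentre is formed. Two selectivities are needed: ring A and not ring C must close, and it must close at C4a. The first is secured by the Z geometry set in step 3, which holds ring A cis to the methoxyvinyl arm; this isomer is also expected to be favoured if the radical cation rotates, because the ortho-substituted ring A is twisted in any case while ring C can then lie in plane. The second is secured by constitution, C4a being the only hydrogen-bearing ortho carbon of ring A and para to the C2 methoxy. The benzyl and methyl aryl ethers are oxidised only at higher potential, and the charge is limited to spare the product.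

Step 6
Reactants: 8 1-(benzyloxy)-8-(3,4-dimethoxyphenyl)-2,6-dimethoxynaphthalene
Product: 9 8-(3,4-dimethoxyphenyl)-2,6-dimethoxynaphthalen-1-ol
Conditions: H2 (1 atm), Pd/C (10% palladium on carbon), EtOAc, rt; used directly under argon
Reagents that add atoms: none
Why: Hydrogenolysis of a benzyl aryl ether; methyl ethers, the biaryl bond and the naphthalene core are inert at atmospheric pressure, and the air-sensitive naphthol is taken on without storage.

Step 7
Reactants: 9 8-(3,4-dimethoxyphenyl)-2,6-dimethoxynaphthalen-1-ol
Product: 10 8-(3,4-dimethoxyphenyl)-2,6-dimethoxynaphthalene-1,4-dione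
Conditions: (KSO3)2NO (Fremy's salt, 2.5 equiv), aq. KH2PO4, acetone, 0 °C to rt
Reagents that add atoms: potassium nitrosodisulfonate, [K+].[K+].[O]N(S(=O)(=O)[O-])S(=O)(=O)[O-]
Why: Teuber oxidation: one nitroxide radical abstracts the phenolic hydrogen, a second couples through oxygen at C4, para to the hydroxyl (the ortho carbon C2 is blocked by methoxy), and loss of imidodisulfonate gives the 1,4-quinone. Rings B and C carry no free hydroxyl and should not react with this mild radical.

## Compound list

1 | 2-(benzyloxy)-3-methoxybenzaldehyde | COc1cccc(C=O)c1OCc1ccccc1 | starting material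
2 | 2-(benzyloxy)-1-ethynyl-3-methoxybenzene | C#Cc1cccc(OC)c1OCc1ccccc1 | intermediate
3 | lithium [2-(benzyloxy)-3-methoxyphenyl]ethynide | [Li]C#Cc1cccc(OC)c1OCc1ccccc1 | intermediate (not isolated)
4 | methyl 3-[2-(benzyloxy)-3-methoxyphenyl]prop-2-ynoate | COC(=O)C#Cc1cccc(OC)c1OCc1ccccc1 | intermediate
5 | 3,4-dimethoxyphenylboronic acid | COc1ccc(B(O)O)cc1OC | starting material
6 | methyl (Z)-3-[2-(benzyloxy)-3-methoxyphenyl]-3-(3,4-dimethoxyphenyl)prop-2-enoate | COC(=O)/C=C(\c1cccc(OC)c1OCc1ccccc1)c1ccc(OC)c(OC)c1 | intermediate
7 | 2-(benzyloxy)-1-[(1Z)-1-(3,4-dimethoxyphenyl)-3-methoxybuta-1,3-dien-1-yl]-3-methoxybenzene | C=C(OC)/C=C(\c1cccc(OC)c1OCc1ccccc1)c1ccc(OC)c(OC)c1 | intermediate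
8 | 1-(benzyloxy)-8-(3,4-dimethoxyphenyl)-2,6-dimethoxynaphthalene | COc1ccc2cc(OC)cc(-c3ccc(OC)c(OC)c3)c2c1OCc1ccccc1 | intermediate
9 | 8-(3,4-dimethoxyphenyl)-2,6-dimethoxynaphthalen-1-ol | COc1ccc2cc(OC)cc(-c3ccc(OC)c(OC)c3)c2c1O | intermediate
10 | 8-(3,4-dimethoxyphenyl)-2,6-dimethoxynaphthalene-1,4-dione | COC1=CC(=O)c2cc(OC)cc(-c3ccc(OC)c(OC)c3)c2C1=O | target

## Step count and least certain steps

Total: 7 steps. Longest linear sequence: 7 steps, from **1** to **10**; boronic acid **5** enters in step 3.

**Step 5 (key step, proposed new method).** Three processes may defeat it.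
- The radical cation may be captured by methanol, or may couple intermolecularly, before the ring closes.
- The naphthalene may be oxidised further as it accumulates, since product and substrate are expected to be oxidised at similar potentials.
- Rotation about C7–C8 in the radical cation may bring ring C within reach and give closure onto the wrong ring.

Fallback with known chemistry, leaving the route at ester **6** and rejoining it at naphthalene **8**. Saponification of **6** (LiOH, THF/H2O) gives (Z)-3-[2-(benzyloxy)-3-methoxyphenyl]-3-(3,4-dimethoxyphenyl)prop-2-enoic acid F1. Activation with isobutyl chloroformate and N-methylmorpholine gives the mixed carbonic anhydride F2, which is treated without isolation with CH2N2 to give (Z)-4-[2-(benzyloxy)-3-methoxyphenyl]-1-diazo-4-(3,4-dimethoxyphenyl)but-3-en-2-one F3. Rh2(OAc)4 (divalent rhodium) in CH2Cl2 should generate the carbenoid, which substitutes the cis aryl ring at C4a; this is the aromatic C–H insertion that converts aryl-tethered diazoketones into 2-tetralones and 2-naphthols. Tautomerisation gives 5-(benzyloxy)-4-(3,4-dimethoxyphenyl)-6-methoxynaphthalen-2-ol F4, and O-methylation (MeI, K2CO3, acetone) gives **8**. The same C4a–C5 bond is formed, with C5 delivered as an electrophilic carbenoid, and the alkene geometry of a neutral molecule cannot scramble.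

**Step 4.** Methylenation of a hindered, conjugated ester may be incomplete, and the 2-methoxydiene may hydrolyse during isolation.

Fallback from ester **6** back to diene **7**, making the enol ether by elimination and not by olefination. Treatment of **6** with N,O-dimethylhydroxylamine hydrochloride and i-PrMgCl gives (Z)-3-[2-(benzyloxy)-3-methoxyphenyl]-3-(3,4-dimethoxyphenyl)-N-methoxy-N-methylprop-2-enamide F5. MeMgBr gives (Z)-4-[2-(benzyloxy)-3-methoxyphenyl]-4-(3,4-dimethoxyphenyl)but-3-en-2-one F6. Trimethyl orthoformate in methanol with catalytic pyridinium tosylate gives the dimethyl ketal 2-(benzyloxy)-1-[(1Z)-1-(3,4-dimethoxyphenyl)-3,3-dimethoxybut-1-en-1-yl]-3-methoxybenzene F7. Elimination with Me3SiOTf and i-Pr2NEt gives **7**. The alkene geometry would have to be checked after the acidic ketalisation.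

**Step 7.** Oxidation may spread to the electron-rich rings B and C. Ipso attack at C2 with loss of methanol may give an ortho-quinone. The peri-hindered hydroxyl may slow hydrogen abstraction.

Fallback from naphthol **9** to target **10**, introducing nitrogen at C4 by electrophilic substitution and not oxygen by radical coupling. Azo coupling of **9** with the diazonium salt from 4-aminobenzenesulfonic acid (NaNO2, HCl; then aq. NaOH, 0 °C) should occur para to the naphtholate oxygen and give 4-{(E)-[5-(3,4-dimethoxyphenyl)-4-hydroxy-3,7-dimethoxynaphthalen-1-yl]diazenyl}benzenesulfonic acid F8. Reduction with Na2S2O4 gives 4-amino-8-(3,4-dimethoxyphenyl)-2,6-dimethoxynaphthalen-1-ol F9. Mild oxidation (FeCl3, aq. HCl) and hydrolysis of the quinone imine gives **10**.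

**Step 3.** Carbocupration at the alkyne carbon next to the ortho-benzyloxy group may be slow, allowing protodeboronation of **5**, and the geometry may erode if the alkenylcopper isomerises before protonation.

Fallback from aldehyde **1** to ester **6**, setting the geometry by a Heck reaction. Horner–Wadsworth–Emmons olefination of **1** (trimethyl phosphonoacetate, NaH, THF) gives methyl (E)-3-[2-(benzyloxy)-3-methoxyphenyl]prop-2-enoate F10. Heck arylation with 4-iodo-1,2-dimethoxybenzene (Pd(OAc)2, Bu4NCl, NaHCO3, DMF, 90 °C; divalent palladium precatalyst) then gives **6**. Syn-carbopalladation and syn-β-hydride elimination place the incoming ring C trans to the ester and ring A cis to it.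

## Further compounds

F1 | step 5 | (Z)-3-[2-(benzyloxy)-3-methoxyphenyl]-3-(3,4-dimethoxyphenyl)prop-2-enoic acid | OC(=O)/C=C(\c1cccc(OC)c1OCc1ccccc1)c1ccc(OC)c(OC)c1
F2 | step 5 | (Z)-3-[2-(benzyloxy)-3-methoxyphenyl]-3-(3,4-dimethoxyphenyl)prop-2-enoic 2-methylpropyl carbonic anhydride | CC(C)COC(=O)OC(=O)/C=C(\c1cccc(OC)c1OCc1ccccc1)c1ccc(OC)c(OC)c1
F3 | step 5 | (Z)-4-[2-(benzyloxy)-3-methoxyphenyl]-1-diazo-4-(3,4-dimethoxyphenyl)but-3-en-2-one | [N-]=[N+]=CC(=O)/C=C(\c1cccc(OC)c1OCc1ccccc1)c1ccc(OC)c(OC)c1
F4 | step 5 | 5-(benzyloxy)-4-(3,4-dimethoxyphenyl)-6-methoxynaphthalen-2-ol | COc1ccc2cc(O)cc(-c3ccc(OC)c(OC)c3)c2c1OCc1ccccc1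
F5 | step 4 | (Z)-3-[2-(benzyloxy)-3-methoxyphenyl]-3-(3,4-dimethoxyphenyl)-N-methoxy-N-methylprop-2-enamide | CON(C)C(=O)/C=C(\c1cccc(OC)c1OCc1ccccc1)c1ccc(OC)c(OC)c1
F6 | step 4 | (Z)-4-[2-(benzyloxy)-3-methoxyphenyl]-4-(3,4-dimethoxyphenyl)but-3-en-2-one | CC(=O)/C=C(\c1cccc(OC)c1OCc1ccccc1)c1ccc(OC)c(OC)c1
F7 | step 4 | 2-(benzyloxy)-1-[(1Z)-1-(3,4-dimethoxyphenyl)-3,3-dimethoxybut-1-en-1-yl]-3-methoxybenzene | COC(C)(OC)/C=C(\c1cccc(OC)c1OCc1ccccc1)c1ccc(OC)c(OC)c1
F8 | step 7 | 4-{(E)-[5-(3,4-dimethoxyphenyl)-4-hydroxy-3,7-dimethoxynaphthalen-1-yl]diazenyl}benzenesulfonic acid | COc1cc(/N=N/c3ccc(cc3)S(O)(=O)=O)c2cc(OC)cc(-c3ccc(OC)c(OC)c3)c2c1O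
F9 | step 7 | 4-amino-8-(3,4-dimethoxyphenyl)-2,6-dimethoxynaphthalen-1-ol | COc1cc(N)c2cc(OC)cc(-c3ccc(OC)c(OC)c3)c2c1O
F10 | step 3 | methyl (E)-3-[2-(benzyloxy)-3-methoxyphenyl]prop-2-enoate | COC(=O)/C=C/c1cccc(OC)c1OCc1ccccc1
A1 | alternative 1 | 1-(3,4-dimethoxyphenyl)octa-1,7-diyn-3-one | O=C(C#Cc1ccc(OC)c(OC)c1)CCCC#C
A2 | alternative 1 | methoxyacetylene | COC#C
A3 | alternative 1 | 8-(3,4-dimethoxyphenyl)-6-methoxy-3,4-dihydronaphthalen-1(2H)-one | O=C1CCCc2cc(OC)cc(-c3ccc(OC)c(OC)c3)c12
A4 | alternative 1 | 8-(3,4-dimethoxyphenyl)-2-hydroxy-6-methoxynaphthalene-1,4-dione | O=C1C=C(O)C(=O)c2c(-c3ccc(OC)c(OC)c3)cc(OC)cc12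
A5 | alternative 2 | 2-methoxy-1,4-benzoquinone | COC1=CC(=O)C=CC1=O
A6 | alternative 2 | (E)-1-(3,4-dimethoxyphenyl)-3-(tert-butyldimethylsilyloxy)buta-1,3-diene | C=C(O[Si](C)(C)C(C)(C)C)/C=C/c1ccc(OC)c(OC)c1
A7 | alternative 2 | endo cycloadduct, cis-fused 8-(3,4-dimethoxyphenyl)-6-(tert-butyldimethylsilyloxy)-2-methoxy-4a,5,8,8a-tetrahydronaphthalene-1,4-dione (racemic, relative configuration shown) | COC1=CC(=O)[C@H]2CC(O[Si](C)(C)C(C)(C)C)=C[C@@H](c3ccc(OC)c(OC)c3)[C@H]2C1=O
A8 | alternative 3 | 8-ethynyl-1,2,4,6-tetramethoxynaphthalene | C#Cc1cc(OC)cc2c(OC)cc(OC)c(OC)c12
A9 | alternative 3 | 2,3-dimethoxybuta-1,3-diene | C=C(OC)C(=C)OC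
A10 | alternative 3 | 8-(4,5-dimethoxycyclohexa-1,4-dien-1-yl)-1,2,4,6-tetramethoxynaphthalene | COC1=C(OC)CC(=CC1)c1cc(OC)cc2c(OC)cc(OC)c(OC)c12
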